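Atom numbers C1–O30 follow the order of the SMILES of andilesin B; compound numbers 1–43 are those of the steps and of the compound list. In the early monocyclic compounds the ring carbons already carry their final numbers: in 1 the carbonyl carbon is C24, then C25, C29 (ethoxy-bearing), C16, C15 and C14.

## Analysis of the target

Andilesin B (43) is a hexacyclic C25 dilactone. It contains an α,β-unsaturated ε-lactone (ring A: C2, O4, C5, C7, C8, C9, C11), a cyclohexane (ring B), a cyclopentane (ring C), a bicyclo[2.2.2]octenone and an α-alkylidene γ-lactone (ring E) fused to the cage at C19–C24. Of its seven stereocentres (C9, C11, C14, C16, C24, C25, C28) five are quaternary, and C14, C24 and C25 are contiguous. C16, C24 and C25 are tied together by the cage, and ring C forces C27 onto the C14 side of the C25–C29 bridge. The A/B junction is trans, the B/C junction is cis, and the C10 methyl is cis to H28. The sensitive groups are the unsaturated ε-lactone with its tertiary alkyl oxygen, the C18=C19–C20 acceptor and the hindered C29 ketone. The difficulty lies in the crowding around C14, which belongs to rings B and C and to the cage, and in the lack of functional handles in rings B and C (C12, C13 and C27 are methylenes). The strategy rests on one feature: rings A, B and C are fused in a row and share only the bonds C9–C11 and C14–C28. With a C12=C13 double bond and a carbonyl on C27, ring B becomes the retron of a [4+2] cycloaddition.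

## Retrosynthetic reasoning

**C7=C8 last.** The lactone double bond of 43 is taken back to the saturated lactone 41. In 41 the lactone α-methylene C7 is the only enolisable position, so the dehydrogenation can be done selectively at the very end and the conjugate acceptor is absent during all reductions.

**C27 oxygen and C12=C13.** 41 is traced back to cycloadduct 37, which carries a C27 ketone and a C12=C13 double bond. The ketone is the activating group of the dienophile and the alkene is the trace of the diene. C27 is the less hindered of the two ketones (C29 lies between two quaternary carbons), so it can be reduced and deoxygenated selectively.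

**C9–C11 and C14–C28 (key disconnection).** Cutting both bonds of 37 opens rings A, B and C at once and leads to the 14-membered macrolactone 36. Its diene C11=C12–C13=C14 is exocyclic to the cage at C14, and its (Z)-enone C28=C9 is attached to C25 through C27. No other pair of bonds removes three rings and four stereocentres in one step. The forward reaction must give the trans A/B and cis B/C junctions from olefin geometry alone.

**C11=C12 and C27–C28.** 36 is opened at the (E)-disubstituted C11=C12 bond (ring-closing metathesis of 35) and then at C27–C28 (addition of vinyl iodide 33 to aldehyde 26, then oxidation). C11=C12 is remote from all stereocentres and the reaction tolerates the tertiary ester. The C27–C28 cut separates a small cage aldehyde from an acyclic chain whose (Z)-geometry is fixed beforehand.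

**C13=C14 geometry.** The diene of 26 has C12 cis to the quaternary C24, the sterically disfavoured arrangement, so a direct olefination of the C14 ketone 17 would give the wrong isomer. The diene is therefore taken back through enal 23 and allylic alcohol 22 to the allene 20. Hydride delivery to the central carbon C13 from the open C15 side places C12 on the C24 side. 20 comes from ketone 17 by ethynylation and SN2′ reduction.

**C25 quaternary centre and ring E.** 17 is traced to the cage ester 12. C27 and then the C26 methyl are introduced at C25 by two enolate-type alkylations; the second enters from the alkene face because the C14 silyloxy group blocks the other. Ring E closes when the C23 hydroxyl is freed next to the C20 ester.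

**C16–C18 and C19–C24.** The bicyclo[2.2.2]octadiene 12 is cut into the 2-silyloxydiene 10 and methyl propiolate (11). The silyloxy group on C29 directs the ester-bearing carbon C19 to C24, and the C14 silyloxy stereocentre, later oxidised away, controls the face and so the absolute configuration of the cage.

**Diene 10.** 10 goes back, through α′-methylation and a Stork–Danheiser transposition with the C23 stannane 6, to the protected α′-hydroxy vinylogous ester 5. 5 comes from 3-ethoxycyclohex-2-en-1-one (1) by asymmetric epoxidation of its silyl dienol ether 2.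

**Side chain 33.** 33 is cut at C7–C8 into the allylic bromide 30 and the acetate 32. 30 derives from prop-2-yn-1-ol (27) by an anti-carbomagnesiation that fixes the (Z)-iodoalkene, and 32 from 2-methylbut-3-en-2-ol (31).

## Alternatives that were turned down

**Alternative 1:** Ring B is cut at C13–C14 and the six carbons C14, C15, C16, C29, C25, C24 are taken back to a benzene ring. In the forward direction the phenoxide of iodide A2 attacks C13 with its para carbon and gives the spiro[5.5]cyclohexadienone A1.
- For: the oxygen cannot reach the iodide, so C-alkylation is enforced and a six-membered ring forms. The arene already carries C23 and both methyl groups.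
- Against: A1 still lacks the bicyclo[2.2.2]octene, ring C and both lactones, and ring A is a carbocycle that needs a later Baeyer–Villiger expansion. The arene is unsymmetrical, so the two rotamers about C28–C14 lead to the two C14 epimers, and nothing in A2 clearly discriminates between them.
- Comparison: the key step of alternative 1 is more dependable than a transannular cycloaddition. The chosen strategy offers three rings, two C–C bonds and four stereocentres in one step from a convergent precursor, and leaves only redox adjustments afterwards.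

**Alternative 2:** The cage is cut at C15–C16. Irradiation of ene-dione A4 transfers a hydrogen from the C15 methyl to the excited C19 carbonyl oxygen, and the biradical, delocalised over C19–C18–C16, closes at C16 to give dione A3.
- For: a bond between a methyl group and a fully substituted carbon is made without prefunctionalisation, and the cage geometry dictates C16.
- Against: the biradical can also close at C19 (cyclobutanol) or revert. The excited ene-dione can take hydrogen from C23 or the C26 methyl, and the diketone product is itself photolabile. A4 needs the contiguous quaternary carbons C14, C24 and C25 in place without the help of the cage.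
- Comparison: the risk is at least as high as that of the chosen key step and sits later, on a more advanced and less convergent intermediate.

**Alternative 3:** The cage is cut at C16–C18 and C19–C24. In A6 the silyloxydiene C24=C25–C29(OSi)=C16 adds the propiolate ester tethered through O22 and gives A5, closing ring E and the bicyclooctadiene.
- For: the tether fixes the regiochemistry and lowers the entropic cost. Two quaternary bridgeheads and the lactone form together, and the remaining silyl enol ether is placed to close ring C by alkylation at C27.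
- On this point alternative 3 is as strong or stronger: step 7 of the chosen route uses the same type of cycloaddition in intermolecular form and must rely on electronic regiocontrol.
- Against: A6 requires the spiro centre C14 and rings A and B first, so the route is linear. The two diene faces differ only through the C13 and C28 arms.
- Comparison: the chosen strategy builds the cage on a small ring and lets it template rings A–C in one step; it accepts a riskier key step in exchange.

Key step: step 27

Remark: the D-fructose-derived Shi ketone is assumed to deliver oxygen to the face of 2 that gives (R)-4, by analogy with 1-substituted cyclohexenes; if the sense is opposite, the enantiomeric ketone is used.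
Remark: stannane 6 is taken as a purchasable reagent.

## Route

Step 1
Reactants: 1 3-ethoxycyclohex-2-en-1-one
Product: 2 tert-butyl[(3-ethoxycyclohexa-1,3-dien-1-yl)oxy]dimethylsilane
Conditions: LiN(iPr)2, THF, −78 °C; TBSCl, DMPU, −78 °C → rt
Reagents that add atoms: tert-butyldimethylsilyl chloride, CC(C)(C)[Si](C)(C)Cl
Why: Kinetic α′-deprotonation of the vinylogous ester and O-silylation give the cross-conjugated silyl dienol ether (silyl enol ether formation).

Step 2
Reactants: 2 tert-butyl[(3-ethoxycyclohexa-1,3-dien-1-yl)oxy]dimethylsilane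
Product: 4 (R)-3-ethoxy-6-hydroxycyclohex-2-en-1-one, via silyloxy epoxide 3 (not isolated)
Conditions: D-fructose-derived Shi ketone (30 mol %), Oxone (KHSO5), K2CO3, Bu4NHSO4 (cat.), MeCN–dimethoxymethane/aq. Na2B4O7 buffer, 0 °C; aqueous work-up
Reagents that add atoms: Oxone (potassium peroxymonosulfate), [K+].[O-]S(=O)(=O)OO
Why: Shi asymmetric epoxidation attacks the more nucleophilic silyl enol ether double bond (Rubottom-type regiochemistry) and the silyloxy epoxide collapses to the α′-hydroxy ketone. The chiral dioxirane sets the temporary C14 stereocentre as R through its spiro transition state.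

Step 3
Reactants: 4 (R)-3-ethoxy-6-hydroxycyclohex-2-en-1-one
Product: 5 (R)-6-[(tert-butyldimethylsilyl)oxy]-3-ethoxycyclohex-2-en-1-one
Conditions: TBSCl, imidazole, DMF, rt
Reagents that add atoms: tert-butyldimethylsilyl chloride, CC(C)(C)[Si](C)(C)Cl
Why: Standard silylation of a secondary alcohol; the bulky silyl ether later directs the cycloaddition and the C25 methylation.

Step 4
Reactants: 5 (R)-6-[(tert-butyldimethylsilyl)oxy]-3-ethoxycyclohex-2-en-1-one; 6 tributyl[(methoxymethoxy)methyl]stannane
Product: 8 (R)-4-[(tert-butyldimethylsilyl)oxy]-3-[(methoxymethoxy)methyl]cyclohex-2-en-1-one, via tertiary carbinol 7 (not isolated)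
Conditions: 6, n-BuLi, THF, −78 °C; then 5, −78 °C; then 1 M HCl, THF, 0 °C
Reagents that add atoms: water, O
Why: Stork–Danheiser transposition: tin–lithium exchange gives the α-alkoxymethyllithium, which adds to the vinylogous ester carbonyl (C24); acid hydrolysis of the enol ether and β-elimination give the transposed enone carrying C23. C14 is untouched.

Step 5
Reactants: 8 (R)-4-[(tert-butyldimethylsilyl)oxy]-3-[(methoxymethoxy)methyl]cyclohex-2-en-1-one
Product: 9 (4R)-4-[(tert-butyldimethylsilyl)oxy]-3-[(methoxymethoxy)methyl]-6-methylcyclohex-2-en-1-one (both C16 epimers)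
Conditions: LiN(iPr)2, THF, −78 °C; MeI, −78 → −20 °C
Reagents that add atoms: iodomethane, CI
Why: Kinetic α′-enolate alkylation of a 4-silyloxycyclohexenone installs the C17 methyl; the configuration at C16 is irrelevant because C16 becomes sp2 in the next step.

Step 6
Reactants: 9 (4R)-4-[(tert-butyldimethylsilyl)oxy]-3-[(methoxymethoxy)methyl]-6-methylcyclohex-2-en-1-one
Product: 10 tert-butyl({(1R)-2-[(methoxymethoxy)methyl]-5-methyl-4-[(trimethylsilyl)oxy]cyclohexa-2,4-dien-1-yl}oxy)dimethylsilane
Conditions: LiN(iPr)2, THF, −78 °C; Me3SiCl, −78 → 0 °C; non-aqueous work-up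
Reagents that add atoms: chlorotrimethylsilane, C[Si](C)(C)Cl
Why: Kinetic α′-deprotonation and O-silylation give the cross-conjugated 2-silyloxy-1,3-diene C16=C29(OSi)–C25=C24 (silyl dienol ether formation).

Step 7
Reactants: 10 tert-butyl({(1R)-2-[(methoxymethoxy)methyl]-5-methyl-4-[(trimethylsilyl)oxy]cyclohexa-2,4-dien-1-yl}oxy)dimethylsilane; 11 methyl propiolate
Product: 12 methyl 7-[(tert-butyldimethylsilyl)oxy]-1-[(methoxymethoxy)methyl]-4-methyl-5-[(trimethylsilyl)oxy]bicyclo[2.2.2]octa-2,5-diene-2-carboxylate (C16 and C24 as in 43; C14 silyloxy group anti to the C18=C19 bridge)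
Conditions: 11 (5 equiv), toluene, BHT, 90 °C, sealed tube
Reagents that add atoms: none
Why: Normal-demand Diels–Alder reaction of a 2-silyloxydiene with an alkynoate: the nucleophilic terminus C16 bonds to the β-carbon C18 and the ester-bearing C19 to C24 ("para" rule). The propiolate approaches anti to the pseudoaxial C14 silyloxy group, which sets C16 and C24 in the absolute sense of 43; any minor facial isomer is a diastereomer and can be removed before C14 is oxidised.

Step 8
Reactants: 12 methyl 7-[(tert-butyldimethylsilyl)oxy]-1-[(methoxymethoxy)methyl]-4-methyl-5-[(trimethylsilyl)oxy]bicyclo[2.2.2]octa-2,5-diene-2-carboxylate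
Product: 13 methyl 7-[(tert-butyldimethylsilyl)oxy]-6-(hydroxymethyl)-1-[(methoxymethoxy)methyl]-4-methyl-5-oxobicyclo[2.2.2]oct-2-ene-2-carboxylate (both C25 epimers)
Conditions: 37 % aq. HCHO, Yb(OTf)3 (10 mol %), THF, rt
Reagents that add atoms: formaldehyde, C=O
Why: Lanthanide-triflate-catalysed aqueous Mukaiyama aldol reaction (hydroxymethylation) of the trimethylsilyl enol ether introduces C27 at C25; the C25 configuration is set in step 10.

Step 9
Reactants: 13 methyl 7-[(tert-butyldimethylsilyl)oxy]-6-(hydroxymethyl)-1-[(methoxymethoxy)methyl]-4-methyl-5-oxobicyclo[2.2.2]oct-2-ene-2-carboxylate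
Product: 14 methyl 7-[(tert-butyldimethylsilyl)oxy]-6-{[(tert-butyldiphenylsilyl)oxy]methyl}-1-[(methoxymethoxy)methyl]-4-methyl-5-oxobicyclo[2.2.2]oct-2-ene-2-carboxylate (both C25 epimers)
Conditions: TBDPSCl, imidazole, DMF, rt
Reagents that add atoms: tert-butyl(chloro)diphenylsilane, CC(C)(C)[Si](Cl)(c1ccccc1)c1ccccc1
Why: Silylation of the primary alcohol blocks retro-aldol loss of C27 and gives an acid-stable ether that survives step 11.

Step 10
Reactants: 14 methyl 7-[(tert-butyldimethylsilyl)oxy]-6-{[(tert-butyldiphenylsilyl)oxy]methyl}-1-[(methoxymethoxy)methyl]-4-methyl-5-oxobicyclo[2.2.2]oct-2-ene-2-carboxylate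
Product: 15 methyl 7-[(tert-butyldimethylsilyl)oxy]-6-{[(tert-butyldiphenylsilyl)oxy]methyl}-1-[(methoxymethoxy)methyl]-4,6-dimethyl-5-oxobicyclo[2.2.2]oct-2-ene-2-carboxylate (C26 methyl syn to the C18=C19 bridge, C27 syn to C14)
Conditions: LiN(iPr)2, THF, −78 °C; MeI, DMPU, −78 → −20 °C
Reagents that add atoms: iodomethane, CI
Why: Alkylation of the only possible ketone enolate (C25); the face toward the C14–C15 bridge is blocked by the C14 silyloxy group, so the methyl should enter from the C18=C19 side. This sets C25 with C27 on the C14 side, as ring C requires.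

Step 11
Reactants: 15 methyl 7-[(tert-butyldimethylsilyl)oxy]-6-{[(tert-butyldiphenylsilyl)oxy]methyl}-1-[(methoxymethoxy)methyl]-4,6-dimethyl-5-oxobicyclo[2.2.2]oct-2-ene-2-carboxylate
Product: 16 hydroxy keto lactone (cage with γ-lactone C19–C20(=O)–O22–C23–C24, C29 ketone, C14 hydroxyl, C27 tert-butyldiphenylsilyl ether)
Conditions: 1 M HCl in MeOH, 45 °C
Reagents that add atoms: none
Why: Acid methanolysis removes the methoxymethyl and the secondary tert-butyldimethylsilyl ether while the primary tert-butyldiphenylsilyl ether is expected to survive. The freed C23 hydroxyl lactonises onto the adjacent C20 ester; the C14 hydroxyl points away from C20 and cannot compete.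

Step 12
Reactants: 16 hydroxy keto lactone
Product: 17 diketo lactone (C14 and C29 ketones, C27 tert-butyldiphenylsilyl ether)
Conditions: Dess–Martin periodinane, CH2Cl2, rt
Reagents that add atoms: none
Why: Dess–Martin oxidation of the secondary alcohol; the controlling C14 stereocentre is erased after it has done its work.

Step 13
Reactants: 17 diketo lactone
Product: 19 C14 ethynyl methyl carbonate (C14 configuration of no consequence), via magnesium alkoxide 18 (not isolated)
Conditions: HC≡CMgBr, LaCl3·2LiCl, THF, 0 °C; then ClCO2Me, 0 °C → rt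
Reagents that add atoms: ethynylmagnesium bromide, C#C[Mg]Br; methyl chloroformate, COC(=O)Cl
Why: Lanthanum-promoted 1,2-addition of the small acetylide to the C14 ketone (C29 lies between two quaternary carbons and the lactone is less electrophilic), followed by acylation of the tertiary alkoxide; this brings in C13 and C12.

Step 14
Reactants: 19 C14 ethynyl methyl carbonate
Product: 20 C14 vinylidene compound (allene C14=C13=C12H2)
Conditions: Pd2(dba)3·CHCl3 (2.5 mol %), PBu3 (10 mol %), HCO2NH4, THF, rt
Reagents that add atoms: none
Why: Palladium-catalysed formate hydrogenolysis of a tertiary propargylic carbonate: zerovalent palladium ionises the carbonate to an allenylpalladium species and hydride from formate is delivered SN2′ to give the 1,1-disubstituted allene.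

Step 15
Reactants: 20 C14 vinylidene compound
Product: 22 (13Z)-allylic alcohol (C12 hydroxymethyl cis to C24), via allylborane 21 (not isolated)
Conditions: (c-C6H11)2BH (from BH3·SMe2 and cyclohexene, THF, 0 °C), then 20, −20 → 0 °C; then aq. NaOAc, 30 % H2O2, 0 °C
Reagents that add atoms: hydrogen peroxide, OO
Why: Kinetic hydroboration of a 1,1-disubstituted allene at the terminal double bond: boron goes to C12 and hydrogen to the central C13 from the open C15 side, so C12 is turned toward the crowded C24 side. Oxidation at low temperature before any 1,3-boron shift keeps the geometry.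

Step 16
Reactants: 22 (13Z)-allylic alcohol
Product: 23 (13Z)-enal (C12 aldehyde)
Conditions: MnO2, CH2Cl2, rt
Reagents that add atoms: none
Why: Neutral allylic oxidation with manganese dioxide, chosen to avoid acid- or base-mediated Z/E isomerisation.

Step 17
Reactants: 23 (13Z)-enal
Product: 24 (13Z)-diene C14=C13–C12=CH2 with C27 tert-butyldiphenylsilyl ether
Conditions: Ph3PCH3Br, KN(SiMe3)2, THF, −78 °C; then 23, −78 → 0 °C
Reagents that add atoms: methyltriphenylphosphonium bromide, C[P+](c1ccccc1)(c1ccccc1)c1ccccc1.[Br-]
Why: Wittig methylenation of the aldehyde at low temperature; the hindered C29 ketone and the lactone do not react.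

Step 18
Reactants: 24 (13Z)-diene with C27 tert-butyldiphenylsilyl ether
Product: 25 (13Z)-diene C27 alcohol
Conditions: Bu4NF, AcOH (1:1), THF, rt → 40 °C
Reagents that add atoms: none
Why: Buffered fluoride desilylation; the buffer suppresses retro-aldol loss of C27 from the β-hydroxy ketone.

Step 19
Reactants: 25 (13Z)-diene C27 alcohol
Product: 26 (13Z)-diene C27 aldehyde
Conditions: Dess–Martin periodinane, pyridine, CH2Cl2, 0 °C
Reagents that add atoms: none
Why: Dess–Martin oxidation of a neopentyl primary alcohol to the non-enolisable β-keto aldehyde under buffered conditions.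

Step 20
Reactants: 27 prop-2-yn-1-ol
Product: 29 (Z)-3-iodo-2-methylprop-2-en-1-ol, via alkenylmagnesium alkoxide 28 (not isolated)
Conditions: MeMgBr (2.5 equiv), CuI (10 mol %), Et2O, −10 °C → rt; then I2, −10 °C
Reagents that add atoms: methylmagnesium bromide, C[Mg]Br; iodine, II
Why: Copper-catalysed anti-carbomagnesiation of the propargylic alkoxide puts the methyl on the internal carbon and magnesium cis to the CH2O group in a chelate; iodinolysis with retention gives the (Z)-iodoalkene (C28, C9, C10, C8).

Step 21
Reactants: 29 (Z)-3-iodo-2-methylprop-2-en-1-ol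
Product: 30 (Z)-3-bromo-1-iodo-2-methylprop-1-ene
Conditions: CBr4, PPh3, CH2Cl2, 0 °C
Reagents that add atoms: carbon tetrabromide, BrC(Br)(Br)Br
Why: Appel bromination of the primary allylic alcohol without touching the vinyl iodide.

Step 22
Reactants: 31 2-methylbut-3-en-2-ol
Product: 32 2-methylbut-3-en-2-yl acetate
Conditions: Ac2O, Et3N, DMAP (cat.), CH2Cl2, rt
Reagents that add atoms: acetic anhydride, CC(=O)OC(C)=O
Why: DMAP-catalysed acylation of a tertiary alcohol; the acetyl group supplies C5 and C7, the alcohol O4, C2 and C11.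

Step 23
Reactants: 32 2-methylbut-3-en-2-yl acetate; 30 (Z)-3-bromo-1-iodo-2-methylprop-1-ene
Product: 33 2-methylbut-3-en-2-yl (Z)-5-iodo-4-methylpent-4-enoate
Conditions: LiN(iPr)2, THF, −78 °C; then 30, DMPU, −78 → −40 °C
Reagents that add atoms: none
Why: Ester enolate alkylation with a reactive allylic bromide forms C7–C8; at −78 °C the ester enolate Claisen rearrangement of the allylic acetate should not compete.

Step 24
Reactants: 26 (13Z)-diene C27 aldehyde; 33 2-methylbut-3-en-2-yl (Z)-5-iodo-4-methylpent-4-enoate
Product: 34 C27 allylic alcohol (both C27 epimers; (9Z)-alkene, tertiary ester, terminal diene)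
Conditions: CrCl2 (6 equiv), NiCl2 (2 mol %), DMSO, rt
Reagents that add atoms: none
Why: Nozaki–Hiyama–Kishi reaction: the alkenylchromium species formed with retention of the (Z)-geometry adds only to the aldehyde, not to ketone, lactone or ester, and forms C27–C28.

Step 25
Reactants: 34 C27 allylic alcohol
Product: 35 seco-triene: (9Z)-enone C28=C9–C27(=O), terminal (13Z)-diene, 2-methylbut-3-en-2-yl ester
Conditions: Dess–Martin periodinane, pyridine, CH2Cl2, 0 °C
Reagents that add atoms: none
Why: Dess–Martin oxidation of the allylic alcohol gives the (Z)-enone without isomerisation and removes the C27 stereocentre.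

Step 26
Reactants: 35 seco-triene
Product: 36 14-membered macrolactone triene ((9Z,11E,13Z), C27 ketone)
Conditions: second-generation Grubbs catalyst (H2IMes)(PCy3)Cl2Ru=CHPh (10 mol %), toluene (1 mM), 80 °C
Reagents that add atoms: none
Why: Ring-closing metathesis between the diene terminus and the vinyl group on C2 forms C11=C12 with loss of ethylene. The trisubstituted C13=C14 and C9=C28 bonds are too hindered to engage, and the (E)-alkene is expected in a 14-membered conjugated diene.

Step 27
Reactants: 36 14-membered macrolactone triene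
Product: 37 12,13-didehydro-7,8-dihydro-27-oxoandilesin B (hexacycle with C12=C13, C27 ketone, saturated ε-lactone)
Conditions: toluene (1 mM), BHT, 120 °C, sealed base-washed tube
Reagents that add atoms: none
Why: The thermal reaction is a concerted, suprafacial [4+2] cycloaddition across the 14-membered ring (transannular Diels–Alder); the closest known reaction type is the transannular cycloaddition of 14-membered macrocyclic trienes, supported by intramolecular Diels–Alder reactions of (Z)-dienes with a three-atom tether. Ring B closes as the cyclohexene of the cycloaddition itself (C9–C11 and C14–C28, new C12=C13), ring C in the fused five-membered mode through the link C24–C25–C27 between diene terminus C14 and dienophile carbon C28, and ring A in the fused seven-membered mode through the lactone link C2–O4–C5–C7–C8 between C11 and C9. C9 and C28 are controlled by the (Z)-enone: suprafacial addition keeps C8 and C27 cis on ring B, so the C10 methyl is cis to H28. C11 and C14 are controlled by the diene: C2 is the outside substituent of the (11E) bond and C15 the outside substituent on C14, so they end cis, and H11 ends cis to C24. The C24–C25–C27 link can bridge C14 and C28 only on one face of ring B (cis B/C), which places C8 on the face opposite to C2 (trans A/B). The absolute sense comes from the cage, because C27 hangs from C25 on the C14 side and C28 can reach C14 only on the face of C13=C14 turned toward the C25–C29 bridge. The step needs the cycloaddition to outrun ester elimination and enone isomerisation and to give one diastereomer; the two tethers, the rigid core, the absence of hydrogen on C24 and C2 (no 1,5-hydrogen shift of the diene) and the LUMO-lowering C27 carbonyl are expected to secure this.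

Step 28
Reactants: 37 12,13-didehydro-7,8-dihydro-27-oxoandilesin B
Product: 38 7,8-dihydro-27-oxoandilesin B
Conditions: H2 (1 atm), Pd/C, EtOAc, rt
Reagents that add atoms: none
Why: Catalytic hydrogenation of the cis-disubstituted C12=C13 bond; the trisubstituted, conjugated C18=C19 bond between two quaternary bridgeheads should be much slower. No stereocentre is formed.

Step 29
Reactants: 38 7,8-dihydro-27-oxoandilesin B
Product: 39 7,8-dihydro-27-hydroxyandilesin B (C27 epimers)
Conditions: NaBH4, MeOH–THF, −20 °C
Reagents that add atoms: none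
Why: Borohydride reduces the cyclopentanone-type C27 ketone in preference to the C29 ketone, which lies between two quaternary carbons; low temperature avoids retro-aldol cleavage and lactone methanolysis.

Step 30
Reactants: 39 7,8-dihydro-27-hydroxyandilesin B
Product: 40 O-(C27) 1H-imidazole-1-carbothioate of 39
Conditions: 1,1′-thiocarbonyldiimidazole, DMAP, ClCH2CH2Cl, 80 °C
Reagents that add atoms: 1,1′-thiocarbonyldiimidazole, S=C(n1ccnc1)n1ccnc1
Why: Neutral thioacylation of a hindered secondary alcohol prepares the radical deoxygenation without enolising the lactones.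

Step 31
Reactants: 40 O-(C27) 1H-imidazole-1-carbothioate
Product: 41 7,8-dihydroandilesin B
Conditions: Bu3SnH, AIBN (cat.), toluene, 110 °C
Reagents that add atoms: none
Why: Barton–McCombie deoxygenation: the secondary C27 radical is reduced by the stannane; cyclisation onto C18=C19 would need a strained four- or 5-endo ring and is not expected.

Step 32
Reactants: 41 7,8-dihydroandilesin B
Product: 43 andilesin B, via phenylselanyl lactone 42 (not isolated)
Conditions: LiN(iPr)2, THF, −78 °C; PhSeBr, −78 °C; then 30 % H2O2, pyridine, CH2Cl2, 0 °C → rt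
Reagents that add atoms: none
Why: C7 is the only enolisable position of 41, so the lactone enolate is selenenylated there; the selenoxide undergoes syn-elimination toward C8 and gives the C7=C8 double bond (selenoxide elimination).

## Compound list

1 | 3-ethoxycyclohex-2-en-1-one | CCOC1=CC(=O)CCC1 | starting material
2 | tert-butyl[(3-ethoxycyclohexa-1,3-dien-1-yl)oxy]dimethylsilane | CCOC1=CC(O[Si](C)(C)C(C)(C)C)=CCC1 | intermediate
3 | 1-[(tert-butyldimethylsilyl)oxy]-3-ethoxy-7-oxabicyclo[4.1.0]hept-2-ene (CH carbon R) | CCOC1=C[C@]2(O[Si](C)(C)C(C)(C)C)O[C@@H]2CC1 | intermediate (not isolated)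
4 | (R)-3-ethoxy-6-hydroxycyclohex-2-en-1-one | CCOC1=CC(=O)[C@H](O)CC1 | intermediate
5 | (R)-6-[(tert-butyldimethylsilyl)oxy]-3-ethoxycyclohex-2-en-1-one | CCOC1=CC(=O)[C@H](O[Si](C)(C)C(C)(C)C)CC1 | intermediate
6 | tributyl[(methoxymethoxy)methyl]stannane | CCCC[Sn](CCCC)(CCCC)COCOC | starting material
7 | (6R)-6-[(tert-butyldimethylsilyl)oxy]-3-ethoxy-1-[(methoxymethoxy)methyl]cyclohex-2-en-1-ol (mixture at C1) | CCOC1=CC(O)(COCOC)[C@H](O[Si](C)(C)C(C)(C)C)CC1 | intermediate (not isolated)
8 | (R)-4-[(tert-butyldimethylsilyl)oxy]-3-[(methoxymethoxy)methyl]cyclohex-2-en-1-one | O=C1C=C(COCOC)[C@H](O[Si](C)(C)C(C)(C)C)CC1 | intermediate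
9 | (4R)-4-[(tert-butyldimethylsilyl)oxy]-3-[(methoxymethoxy)methyl]-6-methylcyclohex-2-en-1-one (both C6 epimers) | O=C1C=C(COCOC)[C@H](O[Si](C)(C)C(C)(C)C)CC1C | intermediate
10 | tert-butyl({(1R)-2-[(methoxymethoxy)methyl]-5-methyl-4-[(trimethylsilyl)oxy]cyclohexa-2,4-dien-1-yl}oxy)dimethylsilane | CC1=C(O[Si](C)(C)C)C=C(COCOC)[C@H](O[Si](C)(C)C(C)(C)C)C1 | intermediate
11 | methyl propiolate | C#CC(=O)OC | starting material
12 | methyl 7-[(tert-butyldimethylsilyl)oxy]-1-[(methoxymethoxy)methyl]-4-methyl-5-[(trimethylsilyl)oxy]bicyclo[2.2.2]octa-2,5-diene-2-carboxylate | C[C@]12C=C(C(=O)OC)[C@](COCOC)(C=C1O[Si](C)(C)C)[C@H](O[Si](C)(C)C(C)(C)C)C2 | intermediate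
13 | methyl 7-[(tert-butyldimethylsilyl)oxy]-6-(hydroxymethyl)-1-[(methoxymethoxy)methyl]-4-methyl-5-oxobicyclo[2.2.2]oct-2-ene-2-carboxylate (C25 epimers) | C[C@]12C=C(C(=O)OC)[C@](COCOC)(C(CO)C1=O)[C@H](O[Si](C)(C)C(C)(C)C)C2 | intermediate
14 | tert-butyldiphenylsilyl ether of 13 (C25 epimers) | C[C@]12C=C(C(=O)OC)[C@](COCOC)(C(CO[Si](c3ccccc3)(c3ccccc3)C(C)(C)C)C1=O)[C@H](O[Si](C)(C)C(C)(C)C)C2 | intermediate
15 | methyl 7-[(tert-butyldimethylsilyl)oxy]-6-{[(tert-butyldiphenylsilyl)oxy]methyl}-1-[(methoxymethoxy)methyl]-4,6-dimethyl-5-oxobicyclo[2.2.2]oct-2-ene-2-carboxylate (C26 methyl syn to C18=C19) | C[C@]12C=C(C(=O)OC)[C@](COCOC)([C@@](C)(CO[Si](c3ccccc3)(c3ccccc3)C(C)(C)C)C1=O)[C@H](O[Si](C)(C)C(C)(C)C)C2 | intermediate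
16 | hydroxy keto lactone (ring E closed, C14 hydroxyl, C27 silyl ether) | C[C@]12C=C3C(=O)OC[C@@]3([C@@](C)(CO[Si](c4ccccc4)(c4ccccc4)C(C)(C)C)C1=O)[C@H](O)C2 | intermediate
17 | diketo lactone (C14 and C29 ketones, C27 silyl ether) | C[C@]12C=C3C(=O)OC[C@@]3([C@@](C)(CO[Si](c4ccccc4)(c4ccccc4)C(C)(C)C)C1=O)C(=O)C2 | intermediate
18 | bromomagnesium alkoxide of the C14 ethynyl carbinol (C14 unspecified) | C[C@]12C=C3C(=O)OC[C@@]3([C@@](C)(CO[Si](c4ccccc4)(c4ccccc4)C(C)(C)C)C1=O)C(O[Mg]Br)(C#C)C2 | intermediate (not isolated)
19 | C14 ethynyl methyl carbonate (C14 unspecified) | C[C@]12C=C3C(=O)OC[C@@]3([C@@](C)(CO[Si](c4ccccc4)(c4ccccc4)C(C)(C)C)C1=O)C(OC(=O)OC)(C#C)C2 | intermediate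
20 | C14 vinylidene compound (allene) | C[C@]12C=C3C(=O)OC[C@@]3([C@@](C)(CO[Si](c4ccccc4)(c4ccccc4)C(C)(C)C)C1=O)C(=C=C)C2 | intermediate
21 | (13Z)-C12 dicyclohexylborane | C[C@]12C=C3C(=O)OC[C@@]3([C@@](C)(CO[Si](c4ccccc4)(c4ccccc4)C(C)(C)C)C1=O)/C(=C\CB(C4CCCCC4)C4CCCCC4)C2 | intermediate (not isolated)
22 | (13Z)-allylic alcohol | C[C@]12C=C3C(=O)OC[C@@]3([C@@](C)(CO[Si](c4ccccc4)(c4ccccc4)C(C)(C)C)C1=O)/C(=C\CO)C2 | intermediate
23 | (13Z)-enal | C[C@]12C=C3C(=O)OC[C@@]3([C@@](C)(CO[Si](c4ccccc4)(c4ccccc4)C(C)(C)C)C1=O)/C(=C\C=O)C2 | intermediate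
24 | (13Z)-diene with C27 tert-butyldiphenylsilyl ether | C[C@]12C=C3C(=O)OC[C@@]3([C@@](C)(CO[Si](c4ccccc4)(c4ccccc4)C(C)(C)C)C1=O)/C(=C\C=C)C2 | intermediate
25 | (13Z)-diene C27 alcohol | C[C@]12C=C3C(=O)OC[C@@]3([C@@](C)(CO)C1=O)/C(=C\C=C)C2 | intermediate
26 | (13Z)-diene C27 aldehyde | C[C@]12C=C3C(=O)OC[C@@]3([C@@](C)(C=O)C1=O)/C(=C\C=C)C2 | intermediate
27 | prop-2-yn-1-ol | C#CCO | starting material
28 | bromomagnesium (Z)-3-(bromomagnesio)-2-methylprop-2-en-1-olate | Br[Mg]OC/C(C)=C\[Mg]Br | intermediate (not isolated)
29 | (Z)-3-iodo-2-methylprop-2-en-1-ol | OC/C(C)=C\I | intermediate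
30 | (Z)-3-bromo-1-iodo-2-methylprop-1-ene | BrC/C(C)=C\I | intermediate
31 | 2-methylbut-3-en-2-ol | CC(C)(O)C=C | starting material
32 | 2-methylbut-3-en-2-yl acetate | CC(=O)OC(C)(C)C=C | intermediate
33 | 2-methylbut-3-en-2-yl (Z)-5-iodo-4-methylpent-4-enoate | C=CC(C)(C)OC(=O)CC/C(C)=C\I | intermediate
34 | C27 allylic alcohol (C27 epimers) | C[C@]12C=C3C(=O)OC[C@@]3([C@@](C)(C(O)/C=C(C)\CCC(=O)OC(C)(C)C=C)C1=O)/C(=C\C=C)C2 | intermediate
35 | seco-triene with (9Z)-enone | C[C@]12C=C3C(=O)OC[C@@]3([C@@](C)(C(=O)/C=C(C)\CCC(=O)OC(C)(C)C=C)C1=O)/C(=C\C=C)C2 | intermediate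
36 | 14-membered macrolactone triene (9Z,11E,13Z) | CC1(C)OC(=O)CC/C(C)=C\C(=O)[C@]2(C)[C@@]34COC(=O)C3=C[C@@](C)(C2=O)C/C4=C/C=C/1 | intermediate
37 | 12,13-didehydro-7,8-dihydro-27-oxoandilesin B | CC1(C)OC(=O)CC[C@@]2(C)[C@H]1C=C[C@@]13C[C@@]4(C)C=C5C(=O)OC[C@]51[C@@](C)(C(=O)[C@@H]23)C4=O | intermediate
38 | 7,8-dihydro-27-oxoandilesin B | CC1(C)OC(=O)CC[C@@]2(C)[C@H]1CC[C@@]13C[C@@]4(C)C=C5C(=O)OC[C@]51[C@@](C)(C(=O)[C@@H]23)C4=O | intermediate
39 | 7,8-dihydro-27-hydroxyandilesin B (C27 epimers) | CC1(C)OC(=O)CC[C@@]2(C)[C@H]1CC[C@@]13C[C@@]4(C)C=C5C(=O)OC[C@]51[C@@](C)(C(O)[C@@H]23)C4=O | intermediate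
40 | O-(C27) 1H-imidazole-1-carbothioate of 39 | CC1(C)OC(=O)CC[C@@]2(C)[C@H]1CC[C@@]13C[C@@]4(C)C=C5C(=O)OC[C@]51[C@@](C)(C(OC(=S)n6ccnc6)[C@@H]23)C4=O | intermediate
41 | 7,8-dihydroandilesin B | CC1(C)OC(=O)CC[C@@]2(C)[C@H]1CC[C@@]13C[C@@]4(C)C=C5C(=O)OC[C@]51[C@@](C)(C[C@@H]23)C4=O | intermediate
42 | 7-(phenylselanyl)-7,8-dihydroandilesin B (C7 epimers) | CC1(C)OC(=O)C([Se]c6ccccc6)C[C@@]2(C)[C@H]1CC[C@@]13C[C@@]4(C)C=C5C(=O)OC[C@]51[C@@](C)(C[C@@H]23)C4=O | intermediate (not isolated)
43 | andilesin B | CC1(C)OC(=O)C=C[C@@]2(C)[C@H]1CC[C@@]13C[C@@]4(C)C=C5C(=O)OC[C@]51[C@@](C)(C[C@@H]23)C4=O | target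

## Step count and least certain steps

Total: 32 steps. Longest linear sequence: 28 steps (steps 1–19 and 24–32); the side chain (steps 20–23) joins at step 24.

**Step 27 (key step).** The s-cis conformer of the diene has the quaternary C24 in the inside position, so the barrier may be high. At the temperatures then needed, the (Z)-enone may isomerise through a dienol (1,5-hydrogen shift from C8) and the tertiary allylic ester may eliminate. The fallback leaves the transannular mode and closes ring A afterwards; it sets out from aldehyde 26 and returns at 37.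
- Methyl (Z)-5-iodo-4-methylpent-4-enoate F1 would first be made from bromide 30 and the lithium enolate of methyl acetate.
- Cross-metathesis of 26 with 31 (second-generation Hoveyda–Grubbs catalyst (H2IMes)Cl2Ru=CH(C6H4-2-OiPr)) would give the (11E,13Z)-dienol aldehyde F2.
- Nozaki–Hiyama–Kishi addition of F1 (CrCl2, NiCl2) would give allylic alcohol F3, and Dess–Martin oxidation the open-chain enone F4.
- Heating F4, which carries no tertiary ester and tolerates higher temperature, should give the intramolecular cycloadduct F5 with the same configuration, because the C24–C25–C27 tether alone dictates it.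
- Acid-catalysed lactonisation of the tertiary alcohol of F5 onto the C5 methyl ester (camphorsulfonic acid, toluene, molecular sieves) would give 37.

**Step 15.** A 1,3-boron shift in the allylborane before oxidation would erode the (13Z) geometry, and some boron may add at C13. The fallback sets out from ketone 17 and returns at diene 24.
- Dibromomethylenation (CBr4, PPh3) would give the 1,1-dibromoalkene F6.
- Palladium-catalysed hydrogenolysis (Pd(PPh3)4, Bu3SnH) should remove the less hindered bromine, cis to C15, and leave the (Z)-bromoalkene F7 with bromine cis to C24.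
- Stille coupling of F7 with tributyl(vinyl)stannane would give 24.

**Step 10.** C-methylation of a tetrasubstituted enolate next to the quaternary C24 may be slow, which would let O-methylation or loss of silyloxide compete. The fallback quaternises a softer β-dicarbonyl enolate; it sets out from 13 and returns at 15.
- Dess–Martin oxidation of 13 would give the formyl ketone F8.
- K2CO3 and MeI in acetone would C-methylate it from the same open face to the β-keto aldehyde F9.
- NaBH4 at −78 °C would reduce only the aldehyde to alcohol F10, and silylation with TBDPSCl would give 15.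

**Step 26.** Oligomerisation, formation of some (11Z) isomer in the strained ring, or slow turnover at the hindered vinyl group may occur. The fallback sets the (11E) bond in an open chain and closes the ring at C27–C28; it sets out from 24 and 33 and returns at 36.
- Cross-metathesis of 24 with 33 would give the (11E)-ester F11.
- Buffered Bu4NF would give alcohol F12 and Dess–Martin oxidation the iodo aldehyde F13.
- An intramolecular Nozaki–Hiyama–Kishi reaction at high dilution (CrCl2, NiCl2) would give the macrocyclic allylic alcohol F14, and Dess–Martin oxidation 36.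

**Step 7.** Both diene termini are fully substituted, so the thermal reaction may be slow, and some addition syn to the silyloxy group would erode the facial selectivity. The fallback uses a chelating, Lewis-acid-activated dienophile under catalyst control; it sets out from 10 and returns at 12.
- Cycloaddition of 10 with 3-propioloyloxazolidin-2-one (C#CC(=O)N1CCOC1=O) under Cu(OTf)2 and a bis(oxazoline) ligand of the matched hand, at low temperature, would give the imide adduct F15.
- Methanolysis (MeOMgBr, MeOH) would give the keto methyl ester F16, and LiN(iPr)2 with Me3SiCl would regenerate 12.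

## Further compounds

F1 | step 27 | methyl (Z)-5-iodo-4-methylpent-4-enoate | COC(=O)CC/C(C)=C\I
F2 | step 27 | (11E,13Z)-dienol C27 aldehyde | C[C@]12C=C3C(=O)OC[C@@]3([C@@](C)(C=O)C1=O)/C(=C\C=C\C(C)(C)O)C2
F3 | step 27 | open-chain C27 allylic alcohol methyl ester (C27 epimers) | C[C@]12C=C3C(=O)OC[C@@]3([C@@](C)(C(O)/C=C(C)\CCC(=O)OC)C1=O)/C(=C\C=C\C(C)(C)O)C2
F4 | step 27 | open-chain (9Z)-enone methyl ester with free C2 hydroxyl | C[C@]12C=C3C(=O)OC[C@@]3([C@@](C)(C(=O)/C=C(C)\CCC(=O)OC)C1=O)/C(=C\C=C\C(C)(C)O)C2
F5 | step 27 | seco-37 hydroxy methyl ester (rings B and C closed, ring A open) | COC(=O)CC[C@@]2(C)[C@H](C(C)(C)O)C=C[C@@]13C[C@@]4(C)C=C5C(=O)OC[C@]51[C@@](C)(C(=O)[C@@H]23)C4=O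
F6 | step 15 | C14 dibromomethylene compound | C[C@]12C=C3C(=O)OC[C@@]3([C@@](C)(CO[Si](c4ccccc4)(c4ccccc4)C(C)(C)C)C1=O)C(=C(Br)Br)C2
F7 | step 15 | (Z)-C13 bromoalkene (bromine cis to C24) | C[C@]12C=C3C(=O)OC[C@@]3([C@@](C)(CO[Si](c4ccccc4)(c4ccccc4)C(C)(C)C)C1=O)/C(=C\Br)C2
F8 | step 10 | C25 formyl ketone (C25 epimers or enol) | C[C@]12C=C(C(=O)OC)[C@](COCOC)(C(C=O)C1=O)[C@H](O[Si](C)(C)C(C)(C)C)C2
F9 | step 10 | C25-methyl β-keto aldehyde | C[C@]12C=C(C(=O)OC)[C@](COCOC)([C@@](C)(C=O)C1=O)[C@H](O[Si](C)(C)C(C)(C)C)C2
F10 | step 10 | C25-methyl C27 alcohol | C[C@]12C=C(C(=O)OC)[C@](COCOC)([C@@](C)(CO)C1=O)[C@H](O[Si](C)(C)C(C)(C)C)C2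
F11 | step 26 | (11E,13Z)-diene ester with vinyl iodide and C27 silyl ether | C[C@]12C=C3C(=O)OC[C@@]3([C@@](C)(CO[Si](c4ccccc4)(c4ccccc4)C(C)(C)C)C1=O)/C(=C\C=C\C(C)(C)OC(=O)CC/C(C)=C\I)C2
F12 | step 26 | C27 alcohol of F11 | C[C@]12C=C3C(=O)OC[C@@]3([C@@](C)(CO)C1=O)/C(=C\C=C\C(C)(C)OC(=O)CC/C(C)=C\I)C2
F13 | step 26 | C27 aldehyde with vinyl iodide | C[C@]12C=C3C(=O)OC[C@@]3([C@@](C)(C=O)C1=O)/C(=C\C=C\C(C)(C)OC(=O)CC/C(C)=C\I)C2
F14 | step 26 | macrocyclic C27 allylic alcohol (C27 epimers) | CC1(C)OC(=O)CC/C(C)=C\C(O)[C@]2(C)[C@@]34COC(=O)C3=C[C@@](C)(C2=O)C/C4=C/C=C/1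
F15 | step 7 | N-acyloxazolidinone analogue of 12 | C[C@]12C=C(C(=O)N3CCOC3=O)[C@](COCOC)(C=C1O[Si](C)(C)C)[C@H](O[Si](C)(C)C(C)(C)C)C2
F16 | step 7 | keto methyl ester (12 without the trimethylsilyl group) | C[C@]12C=C(C(=O)OC)[C@](COCOC)(CC1=O)[C@H](O[Si](C)(C)C(C)(C)C)C2
A1 | alternative 1 | spirocyclohexadienone with rings A and B | CC1(C)C6(OCCO6)CC[C@@]2(C)[C@H]1CC[C@]3(C=C(C)C(=O)C(C)=C3COCOC)[C@H]2CO[Si](C)(C)C(C)(C)C
A2 | alternative 1 | iodo phenol precursor of A1 | CC1(C)C6(OCCO6)CC[C@@](C)([C@H]1CCI)[C@H](CO[Si](C)(C)C(C)(C)C)c1cc(C)c(O)c(C)c1COCOC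
A3 | alternative 2 | bicyclo[2.2.2]octane-dione with C29 and C19 ketones | CC1(C)C6(OCCO6)CC[C@@]2(C)[C@H]1CC[C@@]13C[C@@]4(C)CC(=O)[C@]1(COC(C)=O)[C@@](C)(C[C@@H]23)C4=O
A4 | alternative 2 | tetracyclic ene-dione precursor of A3 | CC1(C)C6(OCCO6)CC[C@@]2(C)[C@H]1CC[C@@]1(C)[C@]3(COC(C)=O)C(=O)C=C(C)C(=O)[C@]3(C)C[C@@H]21
A5 | alternative 3 | bicyclo[2.2.2]octadiene lactone with C25=C29 silyl enol ether | CC1(C)C6(OCCO6)CC[C@@]2(C)[C@H]1CC[C@@]1([C@H]2CBr)C[C@@]4(C)C=C5C(=O)OC[C@]51C(C)=C4O[Si](C)(C)C(C)(C)C
A6 | alternative 3 | spirocyclic silyloxydiene propiolate precursor of A5 | CC1(C)C6(OCCO6)CC[C@@]2(C)[C@H]1CC[C@@]1([C@H]2CBr)CC(C)=C(O[Si](C)(C)C(C)(C)C)C(C)=C1COC(=O)C#C
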